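**Retrosynthetic overview**
- The target comes from one global hydrogenation of a benzyl-protected (2R)-alkenol, which saturates the C4=C5 bond and removes both O-benzyl groups.
- That alkenol comes from olefin cross-metathesis of (R)-1-[3,5-bis(benzyloxy)phenyl]pent-4-en-2-ol with 1-tetradecene, which supplies C5–C17.
- The key C2–C3 bond and the C2 stereocentre come from a reagent-controlled asymmetric carbonyl allylation (Brown allylboration) of 3,5-bis(benzyloxy)phenylacetaldehyde.
- The aldehyde comes from methyl 3,5-dihydroxyphenylacetate by benzylation, LiAlH4 reduction and Dess–Martin oxidation.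
- No ring is formed: the only ring, the resorcinol benzene ring, is bought intact.

Assumption: the stereocentre in the SMILES is read as R (OH > CH2Ar > C15 chain > H), so the target is (R)-1-(3,5-dihydroxyphenyl)heptadecan-2-ol; methyl 3,5-dihydroxyphenylacetate, 1-tetradecene and (+)-Ipc2BOMe are taken as catalogue chemicals.

**Route**

Step 1
Reactants: 1 methyl 3,5-dihydroxyphenylacetate
Product: 3 methyl 3,5-bis(benzyloxy)phenylacetate, via mono(benzyl ether) 2 (not isolated)
Conditions: BnBr (2.4 equiv), K2CO3 (3 equiv), acetone, reflux, 16 h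
Reagents that add atoms: benzyl bromide, BrCc1ccccc1
Why: Williamson ether synthesis, in which K2CO3 deprotonates only the phenols (pKa about 10, against about 23 for the ester α-CH2) and the phenoxides displace bromide by SN2 one after the other, so O-benzylation is clean and no stereocentre is involved.

Step 2
Reactants: 3 methyl 3,5-bis(benzyloxy)phenylacetate
Product: 4 2-[3,5-bis(benzyloxy)phenyl]ethanol
Conditions: LiAlH4 (1.0 equiv), THF, 0 °C to rt, 1 h; aqueous work-up
Reagents that add atoms: none
Why: hydride reduction of an ester with LiAlH4 gives the primary alcohol reliably, and aryl benzyl ethers are inert to it.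

Step 3
Reactants: 4 2-[3,5-bis(benzyloxy)phenyl]ethanol
Product: 5 2-[3,5-bis(benzyloxy)phenyl]acetaldehyde
Conditions: Dess–Martin periodinane (1.2 equiv), pyridine (3 equiv), CH2Cl2, 0 °C to rt, 1 h; crude aldehyde used at once
Reagents that add atoms: none
Why: Dess–Martin oxidation stops at the aldehyde under mild, pyridine-buffered, non-aqueous conditions that tolerate benzyl ethers and limit enolisation of the sensitive arylacetaldehyde.

Step 4
Reactants: 5 2-[3,5-bis(benzyloxy)phenyl]acetaldehyde
Product: 7 (R)-1-[3,5-bis(benzyloxy)phenyl]pent-4-en-2-ol, via borinate ester 6 (not isolated)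
Conditions: (+)-Ipc2BOMe [antipode made from (−)-α-pinene] (1.3 equiv), CH2=CHCH2MgBr (1.2 equiv), Et2O, 0 °C to rt, 1 h; then 5, −78 °C, 3 h; then 3 M NaOH, 30% H2O2, rt to 40 °C, 2 h
Reagents that add atoms: allylmagnesium bromide, C=CC[Mg]Br; (+)-B-methoxydiisopinocampheylborane, COB([C@H]1C[C@H]2C[C@@H]([C@@H]1C)C2(C)C)[C@H]1C[C@H]2C[C@@H]([C@@H]1C)C2(C)C (boron carrier; its Ipc2B unit is present only in 6)
Why: Brown asymmetric allylboration (carbonyl allylation), in which the B-allyldiisopinocampheylborane from (−)-α-pinene adds through a closed six-membered chair transition state to the Re face of the aldehyde at −78 °C, faster than enolisation, setting C2 as R (CH2Ar outranks allyl), after which alkaline H2O2 cleaves borinate 6 to the free alcohol.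

Step 5
Reactants: 7 (R)-1-[3,5-bis(benzyloxy)phenyl]pent-4-en-2-ol; 8 1-tetradecene
Product: 9 (2R,4E)-1-[3,5-bis(benzyloxy)phenyl]heptadec-4-en-2-ol
Conditions: second-generation Grubbs catalyst RuCl2(=CHPh)(PCy3)(H2IMes) (5 mol %), 8 (4 equiv), CH2Cl2, 40 °C, 12 h
Reagents that add atoms: none
Why: olefin cross-metathesis of two unhindered terminal alkenes is driven by loss of ethylene and by the excess of the cheap partner, tolerates the free alcohol and the benzyl ethers, leaves C2 untouched and gives mainly the E alkene (any Z isomer converges in step 6).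

Step 6
Reactants: 9 (2R,4E)-1-[3,5-bis(benzyloxy)phenyl]heptadec-4-en-2-ol
Product: 12 (R)-1-(3,5-dihydroxyphenyl)heptadecan-2-ol, via saturated bis(benzyl ether) 10 (not isolated), via saturated mono(benzyl ether) 11 (not isolated)
Conditions: H2 (1 atm), 10% Pd/C, EtOAc/EtOH 1:1, rt, 16 h
Reagents that add atoms: none
Why: heterogeneous catalytic hydrogenation over Pd/C saturates the alkene and then hydrogenolyses both aryl benzyl ethers, while the non-benzylic C2–OH bond and its R configuration are untouched.

**Compound list**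
1 | methyl 3,5-dihydroxyphenylacetate | COC(=O)Cc1cc(O)cc(O)c1 | starting material
2 | methyl 3-(benzyloxy)-5-hydroxyphenylacetate (mono(benzyl ether)) | COC(=O)Cc1cc(O)cc(OCc2ccccc2)c1 | intermediate
3 | methyl 3,5-bis(benzyloxy)phenylacetate | COC(=O)Cc1cc(OCc2ccccc2)cc(OCc2ccccc2)c1 | intermediate
4 | 2-[3,5-bis(benzyloxy)phenyl]ethanol | OCCc1cc(OCc2ccccc2)cc(OCc2ccccc2)c1 | intermediate
5 | 2-[3,5-bis(benzyloxy)phenyl]acetaldehyde | O=CCc1cc(OCc2ccccc2)cc(OCc2ccccc2)c1 | intermediate
6 | O-[(R)-1-[3,5-bis(benzyloxy)phenyl]pent-4-en-2-yl] diisopinocampheylborinate (Ipc groups from (−)-α-pinene; borinate ester) | C=CC[C@@H](OB([C@H]1C[C@H]2C[C@@H]([C@@H]1C)C2(C)C)[C@H]1C[C@H]2C[C@@H]([C@@H]1C)C2(C)C)Cc1cc(OCc2ccccc2)cc(OCc2ccccc2)c1 | intermediate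
7 | (R)-1-[3,5-bis(benzyloxy)phenyl]pent-4-en-2-ol | C=CC[C@@H](O)Cc1cc(OCc2ccccc2)cc(OCc2ccccc2)c1 | intermediate
8 | 1-tetradecene | CCCCCCCCCCCCC=C | starting material
9 | (2R,4E)-1-[3,5-bis(benzyloxy)phenyl]heptadec-4-en-2-ol | CCCCCCCCCCCC/C=C/C[C@@H](O)Cc1cc(OCc2ccccc2)cc(OCc2ccccc2)c1 | intermediate
10 | (R)-1-[3,5-bis(benzyloxy)phenyl]heptadecan-2-ol (saturated bis(benzyl ether)) | CCCCCCCCCCCCCCC[C@@H](O)Cc1cc(OCc2ccccc2)cc(OCc2ccccc2)c1 | intermediate
11 | (R)-1-[3-(benzyloxy)-5-hydroxyphenyl]heptadecan-2-ol (saturated mono(benzyl ether)) | CCCCCCCCCCCCCCC[C@@H](O)Cc1cc(O)cc(OCc2ccccc2)c1 | intermediate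
12 | (R)-1-(3,5-dihydroxyphenyl)heptadecan-2-ol (CNP0283129.1) | CCCCCCCCCCCCCCC[C@@H](O)Cc1cc(O)cc(O)c1 | target

**Totals**
Total step count: 6. Longest linear sequence: 6 steps (1 to 12).

**Three steps most likely to fail**

Step 4 (asymmetric allylation). The arylacetaldehyde 5 is easily enolised, and the magnesium alkoxide present with the borane can cost yield; the enantiomeric excess (checked on 7 by chiral HPLC or Mosher ester) may fall short. The fallback sets out from 5 and replaces the stoichiometric chiral borane by an achiral allyl donor under chiral Lewis-acid catalysis: Keck allylation with allyltributylstannane (1.2 equiv), Ti(OiPr)4 (10 mol %), (R)-BINOL (20 mol %), 4 Å molecular sieves, CH2Cl2, −20 °C, 60 h. The medium is non-basic, and (R)-BINOL sends the allyl group to the Re face, so the same (R)-carbinol results and the route is rejoined at 7. New compounds on the way: none F0.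

Step 3 (oxidation to the labile aldehyde). Aldehyde 5 can self-condense, over-oxidise in air or suffer from the acetic acid released. The fallback sets out from ester 3 and reaches the aldehyde by partial reduction instead of oxidation: i-Bu2AlH (1.05 equiv), CH2Cl2, −78 °C, quench with MeOH at −78 °C, then aqueous potassium sodium tartrate. The aldehyde is released only on cold work-up and never meets an oxidant or acid; alcohol 4 is bypassed and the route is rejoined at 5. New compounds on the way: none F0.

Step 5 (cross-metathesis). Conversion may stall, 7 may homodimerise, or ruthenium hydrides may migrate the double bond. The fallback sets out from 7 and builds the chain by olefination instead of metathesis: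
- Benzylation (NaH, BnBr, Bu4NI cat., THF/DMF, 0 °C to rt) gives (R)-2-(benzyloxy)-1-[3,5-bis(benzyloxy)phenyl]pent-4-ene F1.
- Oxidative cleavage (OsO4 cat., NaIO4, 2,6-lutidine, dioxane/H2O, rt) gives (S)-3-(benzyloxy)-4-[3,5-bis(benzyloxy)phenyl]butanal F2. The spatial arrangement is unchanged; the descriptor changes only because CH2CHO outranks CH2Ar.
- Wittig olefination with the ylide from commercial tridecyltriphenylphosphonium bromide and NaN(SiMe3)2 (THF, −78 °C to rt) gives (2R,4Z)-2-(benzyloxy)-1-[3,5-bis(benzyloxy)phenyl]heptadec-4-ene F3.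
- Hydrogenation as in step 6 (H2, Pd/C, or Pd(OH)2/C if the secondary benzyl ether is slow) saturates the alkene and removes all three benzyl groups, so the route is rejoined at 12.

**Further compounds**
F0 | step 4 | none | none
F0 | step 3 | none | none
F1 | step 5 | (R)-2-(benzyloxy)-1-[3,5-bis(benzyloxy)phenyl]pent-4-ene | C=CC[C@@H](OCc1ccccc1)Cc1cc(OCc2ccccc2)cc(OCc2ccccc2)c1
F2 | step 5 | (S)-3-(benzyloxy)-4-[3,5-bis(benzyloxy)phenyl]butanal | O=CC[C@@H](OCc1ccccc1)Cc1cc(OCc2ccccc2)cc(OCc2ccccc2)c1
F3 | step 5 | (2R,4Z)-2-(benzyloxy)-1-[3,5-bis(benzyloxy)phenyl]heptadec-4-ene | CCCCCCCCCCCC/C=C\C[C@@H](OCc1ccccc1)Cc1cc(OCc2ccccc2)cc(OCc2ccccc2)c1
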